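**Plan**

- Retrosynthesis: the three esters come off first, then C3–CH3 (cuprate addition to a C1 enone) and the C8/C9 diol (an alkene). The cyclobutane bond C4–C5 is cut next, then C8=C9 (metathesis), C10–CH3, C9–C10 and C5–C11, which leads to 3-ethoxycyclohex-2-en-1-one and an aldehyde from (S)-pantolactone.
- Forward: ring A (six-membered, bought) is joined to the chain by an aldol reaction; ring B (seven-membered) is closed by metathesis to a cis-fused bicyclo[5.4.0]undecenone; ring C (cyclobutane) is closed last by C4–C5 bond formation, which also completes the bicyclo[3.1.1]heptanone.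
- Enabling feature: in the cis-fused bicycle, C4 (α to the C3 carbonyl in ring A) and C5 (carrying a sulfonate in ring B) sit on the two ring-fusion atoms C10 and C11 and are 1,3-syn, so the C4 enolate can displace the C5 leaving group. The carbonyl is afterwards moved from C3 to C1 by a Wharton transposition.
- Stereochemistry: C7 comes from (S)-pantolactone; C5 and C11 from a chelation-controlled Mukaiyama aldol; C10 from cuprate addition trans to the side chain; C4 and C5 (inversion) from the ring closure; C3 from cuprate addition anti to the C10 bridge; C8 and C9 from dihydroxylation anti to O-7.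

Key step: step 14

Remark: carbons of the tricyclic compounds are numbered as in longipinane (C1 ketone carbon of the target, C3 CH–CH3, C4/C5 cyclobutane CH, C6 C(CH3)2, C7–C9 oxygenated, C10 quaternary C–CH3, C11 CH next to C1); the same numbers are used for these atoms in earlier intermediates; angelic acid and tributyl[(methoxymethoxy)methyl]stannane are taken as purchasable reagents.

**Route**

Step 1
Reactants: 1 (S)-pantolactone [(3S)-3-hydroxy-4,4-dimethyloxolan-2-one]
Product: 2 (3S)-3-(benzyloxy)-4,4-dimethyloxolan-2-one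
Conditions: BnOC(=NH)CCl3, TfOH (cat.), CH2Cl2–cyclohexane, 0 °C to rt
Reagents that add atoms: benzyl 2,2,2-trichloroacetimidate N=C(OCc1ccccc1)C(Cl)(Cl)Cl
Why: Acid-catalysed imidate benzylation should protect the hydroxyl without base, so the stereocentre next to the lactone carbonyl (the future C7) is not epimerised.

Step 2
Reactants: 2 (3S)-3-(benzyloxy)-4,4-dimethyloxolan-2-one
Product: 3 (3S)-3-(benzyloxy)-4,4-dimethyloxolan-2-ol (lactol, both anomers)
Conditions: i-Bu2AlH, CH2Cl2, −78 °C; aq. KNaC4H4O6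
Reagents that add atoms: none
Why: Partial hydride reduction of the lactone should stop at the lactol because the aluminium hemiacetal is stable at −78 °C.

Step 3
Reactants: 3 (3S)-3-(benzyloxy)-4,4-dimethyloxolan-2-ol
Product: 4 (3R)-3-(benzyloxy)-2,2-dimethylpent-4-en-1-ol
Conditions: Ph3PCH3Br, KOt-Bu, THF, 0 to 50 °C
Reagents that add atoms: methyltriphenylphosphonium bromide C[P+](c1ccccc1)(c1ccccc1)c1ccccc1.[Br-]
Why: Wittig methylenation of the hydroxy aldehyde in equilibrium with the lactol should give the vinyl group and release the neopentyl primary alcohol, the descriptor changing only because the priorities change.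

Step 4
Reactants: 4 (3R)-3-(benzyloxy)-2,2-dimethylpent-4-en-1-ol
Product: 5 (3R)-3-(benzyloxy)-2,2-dimethylpent-4-enal
Conditions: Dess–Martin periodinane, NaHCO3, CH2Cl2, 0 °C to rt
Reagents that add atoms: none
Why: Dess–Martin oxidation should give the aldehyde, which has a quaternary α-carbon and therefore can neither enolise nor lose the β-benzyloxy group.

Step 5
Reactants: 6 3-ethoxycyclohex-2-en-1-one
Product: 7 1-ethoxy-3-(trimethylsilyloxy)cyclohexa-1,3-diene
Conditions: LiN(i-Pr)2, THF, −78 °C; Me3SiCl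
Reagents that add atoms: chlorotrimethylsilane C[Si](C)(C)Cl
Why: Kinetic deprotonation of the vinylogous ester at C6 (the α′ position, as in Stork–Danheiser alkylations) and O-silylation should give the silyloxy diene.

Step 6
Reactants: 5 (3R)-3-(benzyloxy)-2,2-dimethylpent-4-enal, 7 1-ethoxy-3-(trimethylsilyloxy)cyclohexa-1,3-diene
Product: 8 (6R)-6-[(1R,3R)-3-(benzyloxy)-1-hydroxy-2,2-dimethylpent-4-en-1-yl]-3-ethoxycyclohex-2-en-1-one
Conditions: MgBr2·OEt2, CH2Cl2, −78 to −20 °C; then 0.5 M HCl, THF, 0 °C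
Reagents that add atoms: none
Why: Mukaiyama aldol addition of the silyloxy diene to the aldehyde held as a six-membered magnesium chelate with its β-benzyloxy group should proceed through an open transition state, so that chelation sets the new carbinol centre (the future C5) 1,3-anti to C7 and the open geometry gives the syn relation between the ring CH2 on C11 and the hydroxyl.

Step 7
Reactants: 8 (6R)-6-[(1R,3R)-3-(benzyloxy)-1-hydroxy-2,2-dimethylpent-4-en-1-yl]-3-ethoxycyclohex-2-en-1-one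
Product: 10 (4S)-4-[(1R,3R)-3-(benzyloxy)-1-hydroxy-2,2-dimethylpent-4-en-1-yl]-3-[(methoxymethoxy)methyl]cyclohex-2-en-1-one, via tertiary carbinol 9 (not isolated)
Conditions: Bu3SnCH2OCH2OMe, n-BuLi, THF, −78 °C; then 8; then 1 M HCl, THF, 0 °C to rt
Reagents that add atoms: tributyl[(methoxymethoxy)methyl]stannane CCCC[Sn](CCCC)(CCCC)COCOC
Why: In this Stork–Danheiser transposition, 1,2-addition of the α-alkoxymethyllithium to the vinylogous ester carbonyl and acid hydrolysis with loss of ethanol should give the enone carrying the protected C9 carbon on its β-carbon, with the existing stereocentres untouched.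

Step 8
Reactants: 10 (4S)-4-[(1R,3R)-3-(benzyloxy)-1-hydroxy-2,2-dimethylpent-4-en-1-yl]-3-[(methoxymethoxy)methyl]cyclohex-2-en-1-one
Product: 11 (3R,4S)-4-[(1R,3R)-3-(benzyloxy)-1-hydroxy-2,2-dimethylpent-4-en-1-yl]-3-[(methoxymethoxy)methyl]-3-methylcyclohexan-1-one
Conditions: Me2CuLi (from MeLi, CuI), Me3SiCl, THF, −78 to −30 °C; then 1 M HCl, THF, 0 °C
Reagents that add atoms: methyllithium [Li]C
Why: Silyl-accelerated conjugate addition of the Gilman cuprate should create the quaternary centre C10 with the methyl group trans to the pseudo-axial side chain on the neighbouring carbon (axial attack anti to the γ-substituent), which leaves the oxygenated one-carbon arm cis to the chain.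

Step 9
Reactants: 11 (3R,4S)-4-[(1R,3R)-3-(benzyloxy)-1-hydroxy-2,2-dimethylpent-4-en-1-yl]-3-[(methoxymethoxy)methyl]-3-methylcyclohexan-1-one
Product: 12 (1R,3R)-3-(benzyloxy)-1-{(1S,2R)-2-[(methoxymethoxy)methyl]-2-methyl-4-oxocyclohexyl}-2,2-dimethylpent-4-en-1-yl methanesulfonate
Conditions: MsCl, Et3N, CH2Cl2, −10 °C
Reagents that add atoms: methanesulfonyl chloride CS(=O)(=O)Cl
Why: Sulfonylation through sulfene should activate the hindered secondary alcohol at C5 with retention of configuration.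

Step 10
Reactants: 12 (1R,3R)-3-(benzyloxy)-1-{(1S,2R)-2-[(methoxymethoxy)methyl]-2-methyl-4-oxocyclohexyl}-2,2-dimethylpent-4-en-1-yl methanesulfonate
Product: 13 (1R,3R)-3-(benzyloxy)-1-[(1S,2R)-2-(hydroxymethyl)-2-methyl-4-oxocyclohexyl]-2,2-dimethylpent-4-en-1-yl methanesulfonate
Conditions: Me2BBr, CH2Cl2, −78 °C; aq. NaHCO3
Reagents that add atoms: none
Why: The bromoborane should cleave the methoxymethyl acetal at low temperature without touching the benzyl ether, the mesylate or the ketone.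

Step 11
Reactants: 13 (1R,3R)-3-(benzyloxy)-1-[(1S,2R)-2-(hydroxymethyl)-2-methyl-4-oxocyclohexyl]-2,2-dimethylpent-4-en-1-yl methanesulfonate
Product: 14 (1R,3R)-3-(benzyloxy)-1-[(1S,2R)-2-formyl-2-methyl-4-oxocyclohexyl]-2,2-dimethylpent-4-en-1-yl methanesulfonate
Conditions: Dess–Martin periodinane, NaHCO3, CH2Cl2, rt
Reagents that add atoms: none
Why: Dess–Martin oxidation of the neopentyl primary alcohol should give the aldehyde, whose quaternary α-carbon excludes epimerisation.

Step 12
Reactants: 14 (1R,3R)-3-(benzyloxy)-1-[(1S,2R)-2-formyl-2-methyl-4-oxocyclohexyl]-2,2-dimethylpent-4-en-1-yl methanesulfonate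
Product: 15 (1R,3R)-3-(benzyloxy)-1-[(1S,2S)-2-ethenyl-2-methyl-4-oxocyclohexyl]-2,2-dimethylpent-4-en-1-yl methanesulfonate
Conditions: Ph3PCH3Br, KN(SiMe3)2, THF, −78 to −20 °C
Reagents that add atoms: methyltriphenylphosphonium bromide C[P+](c1ccccc1)(c1ccccc1)c1ccccc1.[Br-]
Why: Wittig methylenation with a slight excess of ylide at low temperature should convert the aldehyde and leave the less electrophilic ketone, the descriptor at the quaternary carbon changing only by priority.

Step 13
Reactants: 15 (1R,3R)-3-(benzyloxy)-1-[(1S,2S)-2-ethenyl-2-methyl-4-oxocyclohexyl]-2,2-dimethylpent-4-en-1-yl methanesulfonate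
Product: 16 (4aS,7R,9R,9aS)-7-(benzyloxy)-4a,8,8-trimethyl-3-oxo-2,3,4,4a,7,8,9,9a-octahydro-1H-benzo[7]annulen-9-yl methanesulfonate (cis-fused)
Conditions: second-generation Grubbs catalyst (5 mol %), toluene, 80 °C
Reagents that add atoms: none
Why: Ring-closing metathesis of the two vinyl groups, which are cis on ring A, should close ring B and so give the cis-fused bicyclo[5.4.0]undecenone.

Step 14
Reactants: 16 (4aS,7R,9R,9aS)-7-(benzyloxy)-4a,8,8-trimethyl-3-oxo-2,3,4,4a,7,8,9,9a-octahydro-1H-benzo[7]annulen-9-yl methanesulfonate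
Product: 18 (4S,5R,7R,10S,11R)-7-(benzyloxy)longipin-8-en-3-one, via potassium enolate 17 (not isolated)
Conditions: KOt-Bu, t-BuOH–THF (1:4), high dilution, 25 to 50 °C
Reagents that add atoms: none
Why: KOt-Bu reversibly converts the C3 ketone of 16 into its enolates, and the C4 enolate 17 displaces the C5 methanesulfonate by intramolecular SN2 attack, the closest known reaction type being the cycloalkylation of cis-fused bicyclic keto sulfonates that builds the cyclobutane of bridged terpene skeletons such as tricyclo[4.4.0.0(2,7)]decanones. The new C4–C5 bond closes the cyclobutane C4–C5–C11–C10 in a 4-exo-tet mode (enolate double bond outside the new ring) and in the same event the six-membered ring C3–C4–C5–C11–C1–C2 (6-exo-tet, enolate double bond inside the ring) and the seven-membered ring C4–C5–C6–C7–C8–C9–C10 (7-exo-tet), so that the fused bicycle should become the longipinane cage. C5 is set by inversion, its mesylate having been placed cis to H-11 by the aldol of step 6, and C4 is set by the cis ring fusion, because C4 can bond to C5 only on the face of ring A that carries C5. The step needs C-alkylation at C4 in preference to elimination, O-alkylation and reaction through the C2 enolate. Elimination is disfavoured because C6 is quaternary and H-11 is syn to the leaving group, the C2 enolate cannot reach the rear of the C5–O bond while C6 is held on the C10 side by ring B, and the enolates interconvert under the protic conditions, so material should drain through the C4 enolate. The product ketone can enolise only toward C2, which protects the new centres from scrambling.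

Step 15
Reactants: 18 (4S,5R,7R,10S,11R)-7-(benzyloxy)longipin-8-en-3-one
Product: 20 (4S,5R,7R,10S,11R)-7-(benzyloxy)longipina-1,8-dien-3-one, via silyl enol ether 19 (not isolated)
Conditions: LiN(i-Pr)2, Me3SiCl, THF, −78 °C; then Pd(OAc)2, MeCN, rt
Reagents that add atoms: none
Why: Saegusa–Ito dehydrogenation should give the C1=C2 enone, because C4 is now a bridgehead of the bicyclo[3.1.1]heptane and the ketone can form an enol ether only toward C2.

Step 16
Reactants: 20 (4S,5R,7R,10S,11R)-7-(benzyloxy)longipina-1,8-dien-3-one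
Product: 21 (1R,2R,4S,5R,7R,10S,11R)-7-(benzyloxy)-1,2-epoxylongipin-8-en-3-one
Conditions: 30% H2O2, NaOH (cat.), MeOH, 0 °C
Reagents that add atoms: hydrogen peroxide OO
Why: Nucleophilic (Weitz–Scheffer) epoxidation should attack only the electron-poor enone, from the face anti to the methyl-bearing C10 bridge, and leave the C8=C9 alkene.

Step 17
Reactants: 21 (1R,2R,4S,5R,7R,10S,11R)-7-(benzyloxy)-1,2-epoxylongipin-8-en-3-one
Product: 22 (1S,4S,5S,7R,10R,11R)-7-(benzyloxy)longipina-2,8-dien-1-ol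
Conditions: N2H4·H2O, AcOH (cat.), MeOH, 0 °C to rt
Reagents that add atoms: none
Why: In the Wharton transposition the hydrazone of the epoxy ketone should lose nitrogen and open the epoxide, which moves the oxygen to C1 and the double bond to C2=C3.

Step 18
Reactants: 22 (1S,4S,5S,7R,10R,11R)-7-(benzyloxy)longipina-2,8-dien-1-ol
Product: 23 (4S,5S,7R,10R,11R)-7-(benzyloxy)longipina-2,8-dien-1-one
Conditions: Dess–Martin periodinane, NaHCO3, CH2Cl2, rt
Reagents that add atoms: none
Why: Oxidation of the allylic alcohol should give the C1 enone and removes the C1 stereocentre, so its configuration in 22 does not matter.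

Step 19
Reactants: 23 (4S,5S,7R,10R,11R)-7-(benzyloxy)longipina-2,8-dien-1-one
Product: 24 (3R,4S,5S,7R,10R,11R)-7-(benzyloxy)longipin-8-en-1-one
Conditions: Me2CuLi (from MeLi, CuI), Et2O, −78 to −20 °C; aq. NH4Cl
Reagents that add atoms: methyllithium [Li]C
Why: Conjugate addition of the Gilman cuprate to the bicyclo[3.1.1]heptenone should occur on the face flanked by H-5 and anti to the C10 methyl bridge, as in cuprate additions to apoverbenone-type enones, which sets C3.

Step 20
Reactants: 24 (3R,4S,5S,7R,10R,11R)-7-(benzyloxy)longipin-8-en-1-one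
Product: 25 (3R,4S,5S,7S,8S,9S,10R,11R)-7-(benzyloxy)-8,9-dihydroxylongipinan-1-one
Conditions: OsO4 (2 mol %), 4-methylmorpholine N-oxide, acetone–H2O, rt
Reagents that add atoms: 4-methylmorpholine N-oxide C[N+]1([O-])CCOCC1; water O
Why: Catalytic OsO4 dihydroxylation of the cis alkene should take place anti to the allylic C7 benzyloxy group and give the 8,9-cis-diol trans to O-7.

Step 21
Reactants: 25 (3R,4S,5S,7S,8S,9S,10R,11R)-7-(benzyloxy)-8,9-dihydroxylongipinan-1-one
Product: 26 (3R,4S,5S,7S,8S,9S,10R,11R)-7-(benzyloxy)-9-hydroxy-1-oxolongipinan-8-yl acetate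
Conditions: Ac2O (1.1 equiv), pyridine, CH2Cl2, −20 to 0 °C
Reagents that add atoms: acetic anhydride CC(=O)OC(C)=O
Why: The C8 hydroxyl is the only one not attached next to a quaternary carbon and should therefore be acetylated selectively.

Step 22
Reactants: 26 (3R,4S,5S,7S,8S,9S,10R,11R)-7-(benzyloxy)-9-hydroxy-1-oxolongipinan-8-yl acetate
Product: 27 (3R,4S,5S,7S,8R,9S,10R,11R)-7,9-dihydroxy-1-oxolongipinan-8-yl acetate
Conditions: H2 (1 atm), Pd(OH)2/C, EtOAc, rt
Reagents that add atoms: none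
Why: Hydrogenolysis should remove the benzyl ether under neutral conditions that leave the ketone, the acetate and the cyclobutane intact, no alkene being left.

Step 23
Reactants: 27 (3R,4S,5S,7S,8R,9S,10R,11R)-7,9-dihydroxy-1-oxolongipinan-8-yl acetate
Product: 28 (3R,4S,5S,7S,8R,9S,10R,11R)-8-acetoxy-1-oxolongipinane-7,9-diyl bis[(2Z)-2-methylbut-2-enoate] (CNP0197834.1)
Conditions: angelic acid, 2,4,6-Cl3C6H2COCl, Et3N, toluene, rt; then 27, 80 °C
Reagents that add atoms: angelic acid [(2Z)-2-methylbut-2-enoic acid] C/C=C(/C)C(=O)O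
Why: Yamaguchi esterification through the mixed anhydride should acylate both hindered secondary hydroxyls, and the absence of a nucleophilic amine catalyst should keep the Z geometry of the angeloyl groups.

**Compound list**

1 | (S)-pantolactone [(3S)-3-hydroxy-4,4-dimethyloxolan-2-one] | CC1(C)COC(=O)[C@H]1O | starting material
2 | (3S)-3-(benzyloxy)-4,4-dimethyloxolan-2-one | CC1(C)COC(=O)[C@H]1OCc2ccccc2 | intermediate
3 | (3S)-3-(benzyloxy)-4,4-dimethyloxolan-2-ol (both anomers) | CC1(C)COC(O)[C@H]1OCc2ccccc2 | intermediate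
4 | (3R)-3-(benzyloxy)-2,2-dimethylpent-4-en-1-ol | OCC(C)(C)[C@H](OCc1ccccc1)C=C | intermediate
5 | (3R)-3-(benzyloxy)-2,2-dimethylpent-4-enal | O=CC(C)(C)[C@H](OCc1ccccc1)C=C | intermediate
6 | 3-ethoxycyclohex-2-en-1-one | CCOC1=CC(=O)CCC1 | starting material
7 | 1-ethoxy-3-(trimethylsilyloxy)cyclohexa-1,3-diene | CCOC1=CC(O[Si](C)(C)C)=CCC1 | intermediate
8 | (6R)-6-[(1R,3R)-3-(benzyloxy)-1-hydroxy-2,2-dimethylpent-4-en-1-yl]-3-ethoxycyclohex-2-en-1-one | O=C1C=C(OCC)CC[C@@H]1[C@@H](O)C(C)(C)[C@H](OCc2ccccc2)C=C | intermediate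
9 | (6R)-6-[(1R,3R)-3-(benzyloxy)-1-hydroxy-2,2-dimethylpent-4-en-1-yl]-3-ethoxy-1-[(methoxymethoxy)methyl]cyclohex-2-en-1-ol (C1 epimers, not isolated) | COCOCC1(O)C=C(OCC)CC[C@@H]1[C@@H](O)C(C)(C)[C@H](OCc2ccccc2)C=C | intermediate
10 | (4S)-4-[(1R,3R)-3-(benzyloxy)-1-hydroxy-2,2-dimethylpent-4-en-1-yl]-3-[(methoxymethoxy)methyl]cyclohex-2-en-1-one | COCOCC1=CC(=O)CC[C@@H]1[C@@H](O)C(C)(C)[C@H](OCc2ccccc2)C=C | intermediate
11 | (3R,4S)-4-[(1R,3R)-3-(benzyloxy)-1-hydroxy-2,2-dimethylpent-4-en-1-yl]-3-[(methoxymethoxy)methyl]-3-methylcyclohexan-1-one | COCOC[C@]1(C)CC(=O)CC[C@@H]1[C@@H](O)C(C)(C)[C@H](OCc2ccccc2)C=C | intermediate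
12 | (1R,3R)-3-(benzyloxy)-1-{(1S,2R)-2-[(methoxymethoxy)methyl]-2-methyl-4-oxocyclohexyl}-2,2-dimethylpent-4-en-1-yl methanesulfonate | COCOC[C@]1(C)CC(=O)CC[C@@H]1[C@@H](OS(C)(=O)=O)C(C)(C)[C@H](OCc2ccccc2)C=C | intermediate
13 | (1R,3R)-3-(benzyloxy)-1-[(1S,2R)-2-(hydroxymethyl)-2-methyl-4-oxocyclohexyl]-2,2-dimethylpent-4-en-1-yl methanesulfonate | OC[C@]1(C)CC(=O)CC[C@@H]1[C@@H](OS(C)(=O)=O)C(C)(C)[C@H](OCc2ccccc2)C=C | intermediate
14 | (1R,3R)-3-(benzyloxy)-1-[(1S,2R)-2-formyl-2-methyl-4-oxocyclohexyl]-2,2-dimethylpent-4-en-1-yl methanesulfonate | O=C[C@]1(C)CC(=O)CC[C@@H]1[C@@H](OS(C)(=O)=O)C(C)(C)[C@H](OCc2ccccc2)C=C | intermediate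
15 | (1R,3R)-3-(benzyloxy)-1-[(1S,2S)-2-ethenyl-2-methyl-4-oxocyclohexyl]-2,2-dimethylpent-4-en-1-yl methanesulfonate | C=C[C@]1(C)CC(=O)CC[C@@H]1[C@@H](OS(C)(=O)=O)C(C)(C)[C@H](OCc2ccccc2)C=C | intermediate
16 | (4aS,7R,9R,9aS)-7-(benzyloxy)-4a,8,8-trimethyl-3-oxo-2,3,4,4a,7,8,9,9a-octahydro-1H-benzo[7]annulen-9-yl methanesulfonate | c1ccccc1CO[C@@H]2C=C[C@]3(C)CC(=O)CC[C@@H]3[C@@H](OS(C)(=O)=O)C2(C)C | intermediate
17 | potassium enolate of 16 (C3–O−, C3=C4; not isolated) | c1ccccc1CO[C@@H]2C=C[C@]3(C)C=C([O-])CC[C@@H]3[C@@H](OS(C)(=O)=O)C2(C)C.[K+] | intermediate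
18 | (4S,5R,7R,10S,11R)-7-(benzyloxy)longipin-8-en-3-one | c1ccccc1CO[C@@H]2C=C[C@]3(C)[C@@H]4[C@@H]([C@H]3CCC4=O)C2(C)C | intermediate
19 | trimethylsilyl enol ether of 18 (C2=C3, 3-OSiMe3; not isolated) | c1ccccc1CO[C@@H]2C=C[C@]3(C)[C@@H]4[C@@H]([C@H]3CC=C4O[Si](C)(C)C)C2(C)C | intermediate
20 | (4S,5R,7R,10S,11R)-7-(benzyloxy)longipina-1,8-dien-3-one | c1ccccc1CO[C@@H]2C=C[C@]3(C)[C@@H]4[C@@H]([C@H]3C=CC4=O)C2(C)C | intermediate
21 | (1R,2R,4S,5R,7R,10S,11R)-7-(benzyloxy)-1,2-epoxylongipin-8-en-3-one | c1ccccc1CO[C@@H]2C=C[C@]3(C)[C@@H]4[C@@H]([C@H]3[C@H]5O[C@H]5C4=O)C2(C)C | intermediate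
22 | (1S,4S,5S,7R,10R,11R)-7-(benzyloxy)longipina-2,8-dien-1-ol | c1ccccc1CO[C@@H]2C=C[C@]3(C)[C@@H]4[C@@H]([C@H]3[C@@H](O)C=C4)C2(C)C | intermediate
23 | (4S,5S,7R,10R,11R)-7-(benzyloxy)longipina-2,8-dien-1-one | c1ccccc1CO[C@@H]2C=C[C@]3(C)[C@@H]4[C@@H]([C@H]3C(=O)C=C4)C2(C)C | intermediate
24 | (3R,4S,5S,7R,10R,11R)-7-(benzyloxy)longipin-8-en-1-one | c1ccccc1CO[C@@H]2C=C[C@]3(C)[C@@H]4[C@@H]([C@H]3C(=O)C[C@H]4C)C2(C)C | intermediate
25 | (3R,4S,5S,7S,8S,9S,10R,11R)-7-(benzyloxy)-8,9-dihydroxylongipinan-1-one | c1ccccc1CO[C@@H]2[C@@H](O)[C@@H](O)[C@]3(C)[C@@H]4[C@@H]([C@H]3C(=O)C[C@H]4C)C2(C)C | intermediate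
26 | (3R,4S,5S,7S,8S,9S,10R,11R)-7-(benzyloxy)-9-hydroxy-1-oxolongipinan-8-yl acetate | c1ccccc1CO[C@@H]2[C@@H](OC(C)=O)[C@@H](O)[C@]3(C)[C@@H]4[C@@H]([C@H]3C(=O)C[C@H]4C)C2(C)C | intermediate
27 | (3R,4S,5S,7S,8R,9S,10R,11R)-7,9-dihydroxy-1-oxolongipinan-8-yl acetate | O[C@@H]1[C@@H](OC(C)=O)[C@@H](O)[C@]2(C)[C@@H]3[C@@H]([C@H]2C(=O)C[C@H]3C)C1(C)C | intermediate
28 | (3R,4S,5S,7S,8R,9S,10R,11R)-8-acetoxy-1-oxolongipinane-7,9-diyl bis[(2Z)-2-methylbut-2-enoate] | C/C=C(/C)C(=O)O[C@@H]1[C@@H](OC(C)=O)[C@@H](OC(=O)/C(C)=C\C)[C@]2(C)[C@@H]3[C@@H]([C@H]2C(=O)C[C@H]3C)C1(C)C | target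

**Step count and risks**

Total steps: 23. Longest linear sequence: 22 steps (steps 1–4 and 6–23; step 5 is a one-step side branch).

Steps most likely to fail:

Step 14. The 4-exo-tet displacement at C5, which is flanked by the quaternary C6, may be so slow that intermolecular aldol condensation, O-alkylation to a bridged enol ether, or unproductive enolisation toward C2 takes over. The fallback sets out from 16 and comes back at 20. The order of dehydrogenation and ring closure is exchanged: Saegusa–Ito oxidation of 16 (LiN(i-Pr)2, Me3SiCl; then Pd(OAc)2) should give the bicyclic dienone (4aS,7R,9R,9aS)-7-(benzyloxy)-4a,8,8-trimethyl-3-oxo-4,4a,7,8,9,9a-hexahydro-3H-benzo[7]annulen-9-yl methanesulfonate F1. In F1, C2 is sp2, so LiN(i-Pr)2 in THF–HMPA at −78 °C should generate irreversibly only the cross-conjugated C4 enolate, which on warming should close onto C5 and give enone 20 directly; step 15 is then not needed.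

Step 6. Incomplete chelation or a closed transition state may erode the facial selectivity at the aldehyde or the syn selectivity, so that C5 and C11 form as mixtures. The fallback sets out from 5 and comes back at 8, and replaces substrate control by an auxiliary-controlled Evans syn-aldol followed by ring construction. 5-Oxohexanoic acid is ketalised with ethylene glycol to 4-(2-methyl-1,3-dioxolan-2-yl)butanoic acid F2. F2 is attached through its pivaloyl mixed anhydride to lithiated (4R)-4-benzyl-1,3-oxazolidin-2-one to give (4R)-4-benzyl-3-[4-(2-methyl-1,3-dioxolan-2-yl)butanoyl]-1,3-oxazolidin-2-one F3. Its boron enolate (Bu2BOTf, i-Pr2NEt) should add to 5 to give the syn-aldol (4R)-4-benzyl-3-{(2R,3R,5R)-5-(benzyloxy)-3-hydroxy-4,4-dimethyl-2-[2-(2-methyl-1,3-dioxolan-2-yl)ethyl]hept-6-enoyl}-1,3-oxazolidin-2-one F4, with both new centres fixed by the auxiliary. Ketal hydrolysis (pyridinium tosylate, wet acetone) and silylation (Et3SiCl, imidazole) should give the keto imide (4R)-4-benzyl-3-[(2R,3R,5R)-5-(benzyloxy)-4,4-dimethyl-2-(3-oxobutyl)-3-(triethylsilyloxy)hept-6-enoyl]-1,3-oxazolidin-2-one F5. LiN(SiMe3)2 should then close the ring by Claisen-type displacement of the oxazolidinone by the methyl ketone enolate, giving (4R)-4-[(1R,3R)-3-(benzyloxy)-2,2-dimethyl-1-(triethylsilyloxy)pent-4-en-1-yl]cyclohexane-1,3-dione F6. Triethyl orthoformate and ethanol with catalytic p-toluenesulfonic acid should form the enol ether at the less hindered carbonyl and remove the silyl group, which gives 8.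

Step 23. Under the forcing conditions needed at two hindered secondary hydroxyls, the angeloyl donor may isomerise from Z to E and the C8 acetate may migrate to a neighbouring hydroxyl. The fallback sets out from 27 and comes back at 28, and builds the Z double bonds only after acylation. Both hydroxyls of 27 are esterified with 2-[bis(2,2,2-trifluoroethoxy)phosphoryl]propanoic acid (dicyclohexylcarbodiimide, cat. 4-dimethylaminopyridine, CH2Cl2) to give 8-acetoxy-1-oxolongipinane-7,9-diyl bis{2-[bis(2,2,2-trifluoroethoxy)phosphoryl]propanoate} F7 (ring configuration of 27, epimers at the phosphonate α-carbons). Still–Gennari olefination of F7 (KN(SiMe3)2, 18-crown-6, THF, −78 °C, acetaldehyde) should then form both (Z)-2-methylbut-2-enoates and give 28.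

Further compounds
F1 | step 14 | (4aS,7R,9R,9aS)-7-(benzyloxy)-4a,8,8-trimethyl-3-oxo-4,4a,7,8,9,9a-hexahydro-3H-benzo[7]annulen-9-yl methanesulfonate | c1ccccc1CO[C@@H]2C=C[C@]3(C)CC(=O)C=C[C@@H]3[C@@H](OS(C)(=O)=O)C2(C)C
F2 | step 6 | 4-(2-methyl-1,3-dioxolan-2-yl)butanoic acid | CC1(CCCC(=O)O)OCCO1
F3 | step 6 | (4R)-4-benzyl-3-[4-(2-methyl-1,3-dioxolan-2-yl)butanoyl]-1,3-oxazolidin-2-one | CC1(CCCC(=O)N2[C@H](Cc3ccccc3)COC2=O)OCCO1
F4 | step 6 | (4R)-4-benzyl-3-{(2R,3R,5R)-5-(benzyloxy)-3-hydroxy-4,4-dimethyl-2-[2-(2-methyl-1,3-dioxolan-2-yl)ethyl]hept-6-enoyl}-1,3-oxazolidin-2-one | O=C(N1[C@H](Cc2ccccc2)COC1=O)[C@H](CCC3(C)OCCO3)[C@@H](O)C(C)(C)[C@H](OCc4ccccc4)C=C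
F5 | step 6 | (4R)-4-benzyl-3-[(2R,3R,5R)-5-(benzyloxy)-4,4-dimethyl-2-(3-oxobutyl)-3-(triethylsilyloxy)hept-6-enoyl]-1,3-oxazolidin-2-one | CC(=O)CC[C@@H](C(=O)N1[C@H](Cc2ccccc2)COC1=O)[C@@H](O[Si](CC)(CC)CC)C(C)(C)[C@H](OCc3ccccc3)C=C
F6 | step 6 | (4R)-4-[(1R,3R)-3-(benzyloxy)-2,2-dimethyl-1-(triethylsilyloxy)pent-4-en-1-yl]cyclohexane-1,3-dione | O=C1CC(=O)CC[C@@H]1[C@@H](O[Si](CC)(CC)CC)C(C)(C)[C@H](OCc2ccccc2)C=C
F7 | step 23 | 8-acetoxy-1-oxolongipinane-7,9-diyl bis{2-[bis(2,2,2-trifluoroethoxy)phosphoryl]propanoate} (ring configuration of 27) | CC(C(=O)O[C@@H]1[C@@H](OC(C)=O)[C@@H](OC(=O)C(C)P(=O)(OCC(F)(F)F)OCC(F)(F)F)[C@]2(C)[C@@H]3[C@@H]([C@H]2C(=O)C[C@H]3C)C1(C)C)P(=O)(OCC(F)(F)F)OCC(F)(F)F
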